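**The question.** I wanted to know how much target stands at the end of each flask, and how that amount moves with the charge.

    intermediate ⇌ target (K1 = 41, k1 = 0.00522 /s)
    starting material + target → side product (k2 = 0.368 /M/s)
    starting material ⇌ intermediate (K3 = 0.242, k3 = 0.0118 /s)

all flasks: time 15 min

| charge | starting material |
|---|---|
| south | 20 mM |
| north-east | 60 mM |
| south-east | 150 mM |

- [target] at the end for south, north-east, south-east, in this order
- how that number moves from the first to the last of them (hardly changes / falls, then rises / rises all the way / falls all the way / rises, then falls)

- percentages count the starting material that a species holds: one side product counts as two
- "hardly changes" means that all values lie within two and a half points (for a concentration: within two and a half percent of the largest)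
- run time (south): 15 min

**One molecule.** I followed one molecule of starting material. Its step to intermediate relaxes in 0.191 min, faster than the 2.16 min of the next step, so I let intermediate stand at 0.242 times the starting material. Target was then made at a pace proportional to the starting material and eaten at a pace proportional to it too. Starting material cancelled, and the balance (a steady state) stood at 0.00522 /s times 0.242 over 0.368 /M/s, or 3.43 mM.

**One number.** Folding in the charge gave the plateau share, 17.2% in south, which is the fraction of the charge standing as target when making and eating balance. It was 5.72% in north-east and 2.29% in south-east. Multiplied by its charge, each gave the same 3.43 mM, so I committed to that level and to "hardly changes".

**The test.** The number assumes that target has reached its balance. Its clock at full charge, ln(2) over the rate constant of the step to side product times the charge, was 1.57 min in south, longer than in the other flasks but shorter than 15 min. I kept the number and marked south as the flask to watch; the clock lengthens as starting material falls.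

**The forecast.** The forecast gave 2.9 mM, 3.1 mM and 3.15 mM, with the shape rises all the way, reasoning that “it settles at a plateau of about 3 mM”. Its values stood below my level, and its shape parted from mine.

**The flask.** The run gave 2.91 mM, 3.14 mM and 3.18 mM, and the shape rises all the way, as the forecast said. In south, target was made 2.39 times as fast as it was used up at 1.85 min, each step taken net, and 1.02 times as fast at the end, close to the balance the plateau share describes. South held 14.5% of its charge as target at the end, against a share of 17.2%. Scaled to south-east, that share is 2.29%, and south-east held 2.12% at the end, as it already had at 7.50 min, with 2.13%.

The numbers come from no measurement; the rest is arithmetic.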